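**Retrosynthetic overview**
1. Target (labdane numbering) ⇒ the C8=C17 exocyclic alkene and the C7 methylene come from a C7=C8 allylic alcohol (C17–OH) by reductive 1,3-transposition, and that alcohol from the C7=C8 enal.
2. Ring B (formed last) ⇒ C7–C8 and C9–C10 are cut together: a ring-A cyclohexene carrying the C5–C6–C7 acetaldehyde arm plus the (E)-enal C17(=O)–C8=C9 that already holds C11–C16 with the butenolide; iron-hydride-initiated radical conjugate addition–aldol annulation, then dehydration.
3. Enabling feature: in ring B the methyl-bearing fusion carbon C10 flanks C9 and is 1,4 to C7, and C8 carries the single exocyclic carbon C17; so C10 can be a tertiary radical (H atom to C1 of a C1=C10 ring-A alkene), C9/C8/C17 the β-carbon, α-carbon and carbonyl of an enal, and C7 an aldehyde on which the C8 enolate closes.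
4. Ring A (formed first): an asymmetric Diels–Alder reaction of a 1-amino-3-siloxybutadiene with methacrolein sets C4; the C1 carbinol (CBS reduction) passes its configuration to C5 in a Claisen rearrangement that also installs C6–C7 and the C1=C10 alkene.
5. Enal: Negishi coupling of 4-bromofuran-2(5H)-one with but-3-enylzinc bromide, then cross-metathesis with crotonaldehyde; the butenolide ring is bought.

Key step: step 9

Numbering: labdane numbering is used for the bicyclic compounds and their precursors (ring A: C1–C5 and C10; ring B: C5–C10; C17 exocyclic on C8; C11–C16 side chain with C15 the lactone carbonyl and C16 its O–CH2; C18 methyl and C19 acetoxymethyl on C4; C20 methyl on C10).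
Assumption: the sense of induction of the oxazaborolidine in step 4 is taken from the usual models; if the opposite sense is found, the enantiomeric catalyst is used.

**Step 1**
Reactants: 1 (E)-1-(dimethylamino)-3-[(tert-butyldimethylsilyl)oxy]buta-1,3-diene; 2 methacrolein (2-methylprop-2-enal)
Product: 5 (4R)-4-(hydroxymethyl)-4-methylcyclohex-2-en-1-one, via cycloadduct aldehyde 3 (not isolated), via amino alcohol 4 (not isolated)
Conditions: tetra(1-naphthyl)-TADDOL (20 mol %) as the single enantiomer that gives (4R)-5, PhMe, −80 °C; LiAlH4, Et2O, −78 → 0 °C; aq. HF, MeCN, 0 → 23 °C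
Reagents that add atoms: none
Why: Hydrogen-bond-catalysed Diels–Alder reaction in which the chiral diol activates methacrolein and shields one of its faces, the amino diene adds endo with the amino carbon next to the new quaternary carbon (this sets C4 as R), and hydride reduction of the aldehyde followed by acid hydrolysis of the silyl enol ether with β-elimination of dimethylamine unmasks the enone.

**Step 2**
Reactants: 5 (4R)-4-(hydroxymethyl)-4-methylcyclohex-2-en-1-one
Product: 6 [(1R)-1-methyl-4-oxocyclohex-2-en-1-yl]methyl acetate
Conditions: Ac2O, pyridine, DMAP (cat.), CH2Cl2, 0 → 23 °C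
Reagents that add atoms: acetic anhydride, CC(=O)OC(C)=O
Why: DMAP-catalysed acylation of the primary alcohol puts the acetate of the target in place early, where it also serves as the protecting group; no stereocenter is touched.

**Step 3**
Reactants: 6 [(1R)-1-methyl-4-oxocyclohex-2-en-1-yl]methyl acetate
Product: 7 [(1R)-3-iodo-1-methyl-4-oxocyclohex-2-en-1-yl]methyl acetate
Conditions: I2, pyridine/CH2Cl2, 0 → 23 °C
Reagents that add atoms: iodine, II
Why: α-Iodination of the enone by conjugate addition of pyridine, iodination of the enolate and elimination places the handle for the C20 methyl on C10; the C4 center is not affected.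

**Step 4**
Reactants: 7 [(1R)-3-iodo-1-methyl-4-oxocyclohex-2-en-1-yl]methyl acetate
Product: 8 [(1R,4S)-4-hydroxy-3-iodo-1-methylcyclohex-2-en-1-yl]methyl acetate
Conditions: (R)-2-methyl-CBS-oxazaborolidine (20 mol %), BH3·SMe2, THF, −30 °C
Reagents that add atoms: none
Why: Corey–Bakshi–Shibata reduction, in which the oxazaborolidine controls the face of 1,2-hydride delivery with the α-iodoalkenyl arm as the large group, so the C1 carbinol (S) is set cis to the acetoxymethyl group irrespective of the remote C4 center; the acetate is inert to borane at this temperature.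

**Step 5**
Reactants: 8 [(1R,4S)-4-hydroxy-3-iodo-1-methylcyclohex-2-en-1-yl]methyl acetate
Product: 9 [(1R,4S)-4-hydroxy-1,3-dimethylcyclohex-2-en-1-yl]methyl acetate
Conditions: SnMe4, Pd2(dba)3 (cat.), AsPh3, CuI, NMP, 60 °C
Reagents that add atoms: tetramethylstannane, C[Sn](C)(C)C
Why: Stille coupling of the alkenyl iodide installs the C20 methyl without moving the alkene; the free allylic alcohol and the acetate are tolerated and no stereocenter is touched.

**Step 6**
Reactants: 9 [(1R,4S)-4-hydroxy-1,3-dimethylcyclohex-2-en-1-yl]methyl acetate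
Product: 11 [(1R,2S)-1,3-dimethyl-2-(2-oxoethyl)cyclohex-3-en-1-yl]methyl acetate, via allyl vinyl ether 10 (not isolated)
Conditions: butyl vinyl ether (solvent), Pd(OCOCF3)2 (cat.), 4,7-diphenyl-1,10-phenanthroline, Et3N, 75 °C; then evaporation, xylenes, 170 °C (sealed tube)
Reagents that add atoms: butyl vinyl ether, C=COCCCC
Why: Palladium-catalysed vinyl transfer gives the allyl vinyl ether, which undergoes the Claisen rearrangement on heating; the suprafacial [3,3] shift delivers C6 to C5 on the face that carried the oxygen at C1, so C5 (S) is set cis to the acetoxymethyl group, and the C1=C10 alkene and the C7 aldehyde arise in the same event.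

**Step 7**
Reactants: 12 4-bromofuran-2(5H)-one; 13 but-3-en-1-ylzinc bromide
Product: 14 4-(but-3-en-1-yl)furan-2(5H)-one
Conditions: PdCl2(dppf) (cat.), THF, 23 → 50 °C
Reagents that add atoms: none
Why: Negishi coupling of the activated β-bromo butenolide with the primary alkylzinc reagent; the bidentate ligand suppresses β-hydride elimination.

**Step 8**
Reactants: 14 4-(but-3-en-1-yl)furan-2(5H)-one; 15 (E)-but-2-enal (crotonaldehyde, 5 equiv)
Product: 16 (E)-5-(5-oxo-2,5-dihydrofuran-3-yl)pent-2-enal
Conditions: second-generation Hoveyda–Grubbs catalyst (5 mol %), CH2Cl2, 40 °C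
Reagents that add atoms: none
Why: Olefin cross-metathesis of the terminal alkene with excess crotonaldehyde should give the E-enal under thermodynamic control, while the electron-poor trisubstituted butenolide alkene does not engage the catalyst.

**Step 9**
Reactants: 11 [(1R,2S)-1,3-dimethyl-2-(2-oxoethyl)cyclohex-3-en-1-yl]methyl acetate; 16 (E)-5-(5-oxo-2,5-dihydrofuran-3-yl)pent-2-enal (3 equiv)
Product: 18 ent-19-acetoxy-17-oxolabda-7,13-dien-15,16-olide, via aldol 17 (not isolated)
Conditions: Fe(acac)3 (30 mol %), PhSiH3, EtOH/(CH2OH)2 5:1, 0 → 23 °C, slow addition of 11; then crude product, TsOH·H2O (cat.), PhMe, 23 °C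
Reagents that add atoms: none
Why: Fe(acac)3 and PhSiH3 form an iron hydride that transfers a hydrogen atom to C1 of the electron-rich C1=C10 alkene of 11; the tertiary C10 radical adds to the β-carbon C9 of enal 16 (Giese addition, C9–C10 bond), the α-formyl radical at C8 is reduced by divalent iron to an iron enolate that adds to the C7 aldehyde (aldol, C7–C8 bond) to give 17, and acid then removes water across C7–C8. The closest known reaction type is the hydrogen-atom-transfer-initiated radical conjugate addition–aldol (radical–polar crossover) annulation of γ,δ-unsaturated aldehydes with enones and enals used to build terpenoid decalins. Ring B is closed in the aldol event in the 6-(enolexo)-exo-trig mode. C10 is controlled by ring A: the enal approaches the radical on the face opposite the C5 acetaldehyde arm and the 1,3-related C4 acetoxymethyl group, which gives the trans ring fusion with the new methyl cis to CH2OAc. C9 is set in the same addition, by the approach that keeps the enal chain anti to C5 and places C8 beside the C6–C7 arm (the arrangement that leads on to closure), so that H9 ends anti to the C10 methyl, while the C7 and C8 centers of 17 are erased by the dehydration. The step needs hydrogen-atom transfer to the C1=C10 alkene and not to the electron-poor enal or butenolide alkenes (secured by the polarity of iron-hydride transfer), addition to the disubstituted enal and not to the β,β-disubstituted butenolide carbon (secured by sterics), and facial selectivity at C9, which rests on sterics alone and is the least secure point.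

**Step 10**
Reactants: 18 ent-19-acetoxy-17-oxolabda-7,13-dien-15,16-olide
Product: 19 ent-19-acetoxy-17-hydroxylabda-7,13-dien-15,16-olide
Conditions: NaBH4, CeCl3·7H2O, MeOH, −78 °C
Reagents that add atoms: none
Why: Luche reduction, a cerium-mediated 1,2-reduction of the aldehyde that at low temperature should leave the butenolide and the acetate untouched; no stereocenter is formed.

**Step 11**
Reactants: 19 ent-19-acetoxy-17-hydroxylabda-7,13-dien-15,16-olide
Product: 22 ent-19-acetoxylabda-8(17),13-dien-15,16-olide (CNP0189477.2), via sulfonylhydrazine 20 (not isolated), via allylic diazene 21 (not isolated)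
Conditions: 2-nitrobenzenesulfonylhydrazide (NBSH), PPh3, DEAD, THF, −30 → 23 °C
Reagents that add atoms: none
Why: Reductive 1,3-transposition of the allylic alcohol: the Mitsunobu reaction with NBSH gives the N-allylic sulfonylhydrazine, loss of the sulfinic acid on warming gives the monoalkyl diazene, and its retro-ene loss of N2 delivers hydrogen to C7 and moves the alkene to C8=C17; C7 becomes a methylene, so no new stereocenter arises and C9 is not touched.

**Compound list**
1 | (E)-1-(dimethylamino)-3-[(tert-butyldimethylsilyl)oxy]buta-1,3-diene | CN(C)/C=C/C(=C)O[Si](C)(C)C(C)(C)C | starting material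
2 | methacrolein (2-methylprop-2-enal) | CC(=C)C=O | starting material
3 | (1R,2S)-4-[(tert-butyldimethylsilyl)oxy]-2-(dimethylamino)-1-methylcyclohex-3-ene-1-carbaldehyde (endo cycloadduct, CHO and NMe2 cis) | O=C[C@]1(C)CCC(O[Si](C)(C)C(C)(C)C)=C[C@@H]1N(C)C | intermediate
4 | [(1R,2S)-4-[(tert-butyldimethylsilyl)oxy]-2-(dimethylamino)-1-methylcyclohex-3-en-1-yl]methanol | OC[C@]1(C)CCC(O[Si](C)(C)C(C)(C)C)=C[C@@H]1N(C)C | intermediate
5 | (4R)-4-(hydroxymethyl)-4-methylcyclohex-2-en-1-one | O=C1CC[C@@](C)(CO)C=C1 | intermediate
6 | [(1R)-1-methyl-4-oxocyclohex-2-en-1-yl]methyl acetate | O=C1CC[C@@](C)(COC(C)=O)C=C1 | intermediate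
7 | [(1R)-3-iodo-1-methyl-4-oxocyclohex-2-en-1-yl]methyl acetate | O=C1CC[C@@](C)(COC(C)=O)C=C1I | intermediate
8 | [(1R,4S)-4-hydroxy-3-iodo-1-methylcyclohex-2-en-1-yl]methyl acetate (OH cis to CH2OAc) | O[C@H]1CC[C@@](C)(COC(C)=O)C=C1I | intermediate
9 | [(1R,4S)-4-hydroxy-1,3-dimethylcyclohex-2-en-1-yl]methyl acetate | O[C@H]1CC[C@@](C)(COC(C)=O)C=C1C | intermediate
10 | [(1R,4S)-4-(ethenyloxy)-1,3-dimethylcyclohex-2-en-1-yl]methyl acetate | C=CO[C@H]1CC[C@@](C)(COC(C)=O)C=C1C | intermediate
11 | [(1R,2S)-1,3-dimethyl-2-(2-oxoethyl)cyclohex-3-en-1-yl]methyl acetate (CH2CHO cis to CH2OAc) | O=CC[C@@H]1[C@](C)(COC(C)=O)CCC=C1C | intermediate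
12 | 4-bromofuran-2(5H)-one | O=C1C=C(Br)CO1 | starting material
13 | but-3-en-1-ylzinc bromide | C=CCC[Zn]Br | starting material
14 | 4-(but-3-en-1-yl)furan-2(5H)-one | C=CCCC1=CC(=O)OC1 | intermediate
15 | (E)-but-2-enal (crotonaldehyde) | C/C=C/C=O | starting material
16 | (E)-5-(5-oxo-2,5-dihydrofuran-3-yl)pent-2-enal | O=C/C=C/CCC1=CC(=O)OC1 | intermediate
17 | ent-19-acetoxy-7-hydroxy-17-oxolabd-13-en-15,16-olide (trans-decalin; 7R,8R drawn, hydroxyl and formyl equatorial, the expected aldol diastereomer; C7 and C8 are of no consequence) | O=C[C@H]1[C@H](O)C[C@@H]2[C@](C)(COC(C)=O)CCC[C@@]2(C)[C@@H]1CCC1=CC(=O)OC1 | intermediate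
18 | ent-19-acetoxy-17-oxolabda-7,13-dien-15,16-olide (trans-fused; H5 and H9 on the face opposite the C10 methyl and the C4 acetoxymethyl) | O=CC1=CC[C@@H]2[C@](C)(COC(C)=O)CCC[C@@]2(C)[C@@H]1CCC1=CC(=O)OC1 | intermediate
19 | ent-19-acetoxy-17-hydroxylabda-7,13-dien-15,16-olide | OCC1=CC[C@@H]2[C@](C)(COC(C)=O)CCC[C@@]2(C)[C@@H]1CCC1=CC(=O)OC1 | intermediate
20 | N-(C17-allylic) N-(2-nitrobenzenesulfonyl)hydrazine derived from 19 | NN(CC1=CC[C@@H]2[C@](C)(COC(C)=O)CCC[C@@]2(C)[C@@H]1CCC1=CC(=O)OC1)S(=O)(=O)c1ccccc1[N+](=O)[O-] | intermediate
21 | C17 monoalkyl diazene derived from 20 | N=NCC1=CC[C@@H]2[C@](C)(COC(C)=O)CCC[C@@]2(C)[C@@H]1CCC1=CC(=O)OC1 | intermediate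
22 | ent-19-acetoxylabda-8(17),13-dien-15,16-olide = [(1R,4aS,5R,8aS)-1,4a-dimethyl-6-methylidene-5-[2-(5-oxo-2,5-dihydrofuran-3-yl)ethyl]decahydronaphthalen-1-yl]methyl acetate | C=C1CC[C@@H]2[C@](C)(COC(C)=O)CCC[C@@]2(C)[C@@H]1CCC1=CC(=O)OC1 | target

**Totals**
Total step count: 11. Longest linear sequence: 9 steps (steps 1–6, 9, 10, 11).

**Steps most likely to fail**

Step 9: the radical addition may show poor facial selectivity at C9 (the C10 face is secured by ring A, the enal face is not), so that a C9 epimer is carried along; simple reduction of the C10 radical may also compete. The fallback sets out from 22, obtained together with the 9-epimer of 22 F1 when the mixture is taken through steps 10 and 11, and comes back at 22. Ozonolysis of the 1,1-disubstituted alkene only (O3, CH2Cl2/MeOH, −78 °C, then Me2S; the electron-poor butenolide alkene reacts far more slowly) should give the 17-nor-8-ketone F2 and the 9-epimer of F2 F3. DBU in toluene at 80 °C equilibrates C9 through the enol toward F2, which has the side chain equatorial; this preference is expected to be modest, so residual F3 is recycled. Takai–Lombardo methylenation of F2 (Zn, CH2Br2, TiCl4, THF/CH2Cl2, 0 → 23 °C), which tolerates esters and lactones, returns 22.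

Step 6: vinyl transfer to the hindered secondary alcohol may stall, and the [3,3] shift to the C5 terminus next to the quaternary C4 may be slower than elimination of the allylic ether to a diene. The fallback sets out from 9 and comes back at 11. Eschenmoser–Claisen rearrangement of 9 with N,N-dimethylacetamide dimethyl acetal (xylenes, 140 °C), in which the ketene N,O-acetal forms and rearranges in one pot, should give the dimethylamide F4 with the same transfer of configuration from C1 to C5. Cp2Zr(H)Cl (THF, 23 °C) then reduces the tertiary amide to aldehyde 11 without touching the acetate.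

Step 11: the Mitsunobu displacement at the hindered C17 carbinol may be slow, and SN2' attack or elimination to a diene may compete. The fallback sets out from 18 and comes back at 22 (step 10 is skipped). Condensation of 18 with p-toluenesulfonylhydrazide (EtOH, 23 °C) gives the tosylhydrazone F5. Reduction with catecholborane (CHCl3, 0 °C) and heating with NaOAc·3H2O expels the sulfinate and N2 from the resulting allylic diazene with the same 1,3-delivery of hydrogen to C7, which gives 22.

**Further compounds**
F1 | step 9 | C9 epimer of 22 | C=C1CC[C@@H]2[C@](C)(COC(C)=O)CCC[C@@]2(C)[C@H]1CCC1=CC(=O)OC1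
F2 | step 9 | ent-19-acetoxy-8-oxo-17-norlabd-13-en-15,16-olide | O=C1CC[C@@H]2[C@](C)(COC(C)=O)CCC[C@@]2(C)[C@@H]1CCC1=CC(=O)OC1
F3 | step 9 | C9 epimer of F2 | O=C1CC[C@@H]2[C@](C)(COC(C)=O)CCC[C@@]2(C)[C@H]1CCC1=CC(=O)OC1
F4 | step 6 | 2-[(1S,6R)-6-(acetoxymethyl)-2,6-dimethylcyclohex-2-en-1-yl]-N,N-dimethylacetamide | CN(C)C(=O)C[C@@H]1[C@](C)(COC(C)=O)CCC=C1C
F5 | step 11 | 4-methylbenzenesulfonylhydrazone of 18 | Cc1ccc(cc1)S(=O)(=O)N/N=C/C1=CC[C@@H]2[C@](C)(COC(C)=O)CCC[C@@]2(C)[C@@H]1CCC1=CC(=O)OC1
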